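Numbering used throughout: **1** methyl 2,4-dimethoxy-6-methylbenzoate; **2** hexanoyl chloride; **3** keto ester; **4** 6,8-dimethoxy isocoumarin; **5** ring A phenol; **6** 2,2,6-trimethyl-4H-1,3-dioxin-4-one; **7** acetyl chloride; **8** keto-dioxinone; **9** diketo-dioxinone; **10** diazo diketo-dioxinone; **11** aryloxy diketo-dioxinone; **12** acylketene; **13** aryloxy triketo allyl ester; **14** aldol adduct; **15** allyl resorcylate; **16** salicylic acid; **17** C6 methyl ether of the target; **18** target.

## Analysis of the target

Compound 18 is a diaryl ether built on a 1H-isochromen-1-one. Benzo ring A is fused to the α-pyranone ring C, C3 carries a pentyl chain, C6 a free hydroxyl, and O8 is bound to C1' of ring B, a 2,4-dihydroxy-6-pentylphenyl group. There is no stereocentre and no double-bond isomerism, so the problem is one of regiochemistry and functional-group tolerance. Ring C is an enol lactone that aqueous base or alkoxide opens to a keto acid, and the three phenols, above all the resorcinol ring B, are easily oxidised and easily attacked by electrophiles. The difficult bond is O8–C1'. C8 lies peri to the lactone carbonyl, to which its oxygen is hydrogen-bonded, and C1' is flanked by the C2' hydroxyl and the C6' pentyl group, so a direct coupling of two arenes is hindered on both sides and must also tell three phenolic oxygens apart. The plan rests on ring B having the substitution pattern of olivetol: oxygen on C2' and C4' and the chain on C6', the pattern of a folded poly-β-carbonyl chain. In the open chain C2' and C6' are ketone carbons, so C1' is the central sp3 carbon of a 1,3-diketone, where the aryloxy group can be installed before ring B exists. Ring B then needs only one carbon–carbon bond, C5'–C6', with C5' carrying a carboxyl group as a temporary activator.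

## Retrosynthetic reasoning

**18 to 17.** The last operation frees the C6 hydroxyl of ring A. One oxygen of ring A must stay masked from the beginning so that only O8 is available when the ether is made. A methyl ether survives carbenoid, ketene and aldol chemistry, and a boron trihalide removes it at the end without cleaving the diaryl ether, which has no sp3 carbon on oxygen, or the enol lactone.

**17 to 15 (through 16).** C5' of ring B bears hydrogen in 17. Going backwards, a carboxyl group is put on C5' (acid 16, ester 15). An acid with hydroxyls ortho and para to the carboxyl loses it on mild heating, so the activator costs one operation. The ester of 15 is an allyl ester rather than a simple alkyl ester because saponification of a doubly ortho-substituted salicylate needs hot aqueous base, which would open ring C. The allyl group is removed by zerovalent palladium under neutral conditions.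

**15 to 13 (the key disconnection).** The C5'–C6' bond of ring B is cut and the three ring oxygens are written as ketones. This gives the open-chain triketo ester 13, a dodecanoate in which C2 becomes C5', C3 becomes C4', C4 becomes C3', C5 becomes C2', C6 becomes C1' and C7 becomes C6'. This cut is preferred over any other ring B bond because it pairs the most acidic methylene that can act as a carbon nucleophile (C2, between ketone and ester) with the one ketone it can reach through a six-membered ring (C7). It also leaves the ether carbon C6 between two ketones, where it can be functionalised. Forward, the step must form one C–C bond, lose water and aromatise, without closing through oxygen or through the other enolisable carbons.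

**13 to 11 (through 12).** The β-keto ester end of 13 is too reactive to carry through the chain assembly, so it is masked as the 2,2-dimethyl-1,3-dioxin-4-one of 11. Heating unmasks it by cycloreversion to acylketene 12, which is captured by the alcohol corresponding to the ester of 13. The mask is removed only after the ether is in place, so no triketo ester exists before it is needed.

**11 to 5 and 10.** The O8–C1' bond is cut at the sp3 stage. The carbon between the two ketones of 11 is the one position in the chain that supports a diazo group (diazo compound 10), and a rhodium carbenoid at that carbon inserts into the O–H bond of phenol 5. This joins two fragments of similar size under neutral conditions and avoids any aryl–oxygen coupling at a hindered arene carbon. The forward step has to favour the intermolecular O–H insertion over reactions of the carbenoid within its own chain.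

**10 to 9 to 8 to 6, 7 and 2.** The diazo group comes from diazo transfer to the most acidic methylene of diketo-dioxinone 9. Compound 9 is assembled linearly: the dienolate of 6 is acetylated with 7 to give 8, and the dianion of 8 is acylated at its terminal carbon with 2. Each bond formed is between a carbonyl and an α-carbon, so the 1,3-oxygen pattern of ring B is written into the chain.

**5 to 4 to 3 to 1 and 2.** The C8 hydroxyl of 5 is unmasked from the dimethyl ether 4 by chelation-controlled cleavage of the ether peri to the lactone carbonyl. The O2–C1 bond of ring C is cut to give keto ester 3 (enol lactonisation forward), and the C4–C3 bond of 3 is cut to give toluate 1 and acid chloride 2 (lateral lithiation and acylation forward). Ring A and ring C are thus made at the correct oxidation level in three classical steps, and the same acid chloride 2 supplies both pentyl chains.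

## Alternatives that were turned down

**Alternative 1:** The O8–C1' bond is formed last-but-few, after the two rings have been tied together as an ester. Depside A1 joins a ring A salicylic acid, carrying a heptynyl group as the latent C3–C4 unit with its chain, to one hydroxyl of the ring B resorcinol. Oxidation of A1 would make the free ring A hydroxyl bond to the ring B carbon para to the remaining phenol, closing the seven-membered ether–lactone of depsidone A2. Cleavage of the ester bridge, 6-endo cyclisation of the acid onto the alkyne and demethylation would follow.
- For: the ether closure is intramolecular and its position is fixed by the tether and the para hydroxyl. Both rings come from simple arenes, with no construction of ring B from a chain. On convergence and on directness of the C–O bond formation this plan is stronger than the chosen one.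
- Against: the ring A hydroxyl is hydrogen-bonded to the ester carbonyl and is a poor nucleophile. The oxidised resorcinol ring can instead give quinones, spiro-dienones or C–C coupled products. The alkyne must survive the oxidant and later cyclise 6-endo rather than 5-exo, and the ester bridge must be opened by a nucleophile at a hindered carbonyl.
- Comparison: the chosen strategy needs no oxidation of an electron-rich phenol and puts the oxygen on an sp3 carbon by a two-electron insertion. The price is a linear build-up of ring B from three small pieces.

**Alternative 2:** The bonds C4a–C4 and C8a–C1 are cut, so that both carbon substituents of ring A are attached in one operation. The silyl aryl triflate A3, which already contains the diaryl ether, would give with fluoride the 3-aryloxy-5-methoxybenzyne. The malonate diester A4 adds through carbon to the aryne carbon remote from the aryloxy group, and the aryl anion then attacks an ester carbonyl. After fragmentation of the four-membered ring this gives homophthalate A5.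
- For: the regiochemistry is set reliably by the inductive effect of the aryloxy group, and two C–C bonds form in one step. On regiochemical certainty of the key step this plan is at least as good as the chosen one.
- Against: the key step closes no ring and does not address the hindered diaryl ether, which must already exist in A3. A3 itself needs several steps (ether formation, ortho silylation, triflation). A5 still has to be hexanoylated at C4, cyclised and decarboxylated to install C3 with its chain, through hydrolytic conditions, and three methyl ethers remain to be cleaved. Malonates also insert less cleanly than β-keto esters, since simple C-arylation competes.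
- Comparison: the chosen strategy spends its key step on the ether problem and on ring B together, and obtains ring A with ring C from 1 in three routine steps.

**Alternative 3:** The bonds C1–O2 and C3–C4 are cut, so ring C arises by cycloaddition. Benzocyclobutenone A6 would open on heating to an ortho-quinoid ketene, which is to add aldehyde A7 across its carbonyl group in a hetero-Diels–Alder reaction to give dihydroisocoumarin A8.
- For: two bonds and ring C form in one step with full atom economy, and the pentyl chain arrives convergently.
- Against: A8 is at the wrong oxidation level. A C3 stereocentre is created only to be destroyed, and the dehydrogenation must be done next to two electron-rich rings, where benzylic halogenation or quinone oxidants also attack the arenes. An unactivated, enolisable aliphatic aldehyde is a weak partner for such ketenes, which dimerise or are captured otherwise. A6 needs an aryne cycloaddition and, again, a preformed diaryl ether.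
- Comparison: the chosen strategy makes ring C directly as the enol lactone and needs no redox adjustment. It offers no cycloaddition shortcut, but its ring A and ring C chemistry is reliable.

Key step: step 9

Remark: compounds 11–14 are drawn as keto forms but should exist as mixtures of enol tautomers; 11–13 are racemic at the aryloxy-bearing carbon and 14 is a mixture of diastereomers, all of which converge on achiral 15.

## Route

**Step 1**
Reactants: 1 methyl 2,4-dimethoxy-6-methylbenzoate; 2 hexanoyl chloride
Product: 3 methyl 2,4-dimethoxy-6-(2-oxoheptyl)benzoate
Conditions: LiN(i-Pr)2 (2.1 equiv), THF, −78 °C; then 2, −78 °C; aq. NH4Cl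
Reagents that add atoms: none
Why: Lateral lithiation of the ortho-toluate gives an ester-stabilised benzylic anion that is C-acylated by the acid chloride (Claisen-type acylation); the second equivalent of base holds the more acidic ketone product as its enolate and so limits double acylation.

**Step 2**
Reactants: 3 methyl 2,4-dimethoxy-6-(2-oxoheptyl)benzoate
Product: 4 6,8-dimethoxy-3-pentyl-1H-isochromen-1-one
Conditions: p-TsOH·H2O (10 mol %), toluene, reflux with removal of MeOH
Reagents that add atoms: none
Why: Acid-catalysed enol lactonisation: the ketone enolises towards the benzylic carbon and the enol oxygen acylates on the neighbouring ester in a 6-exo-trig closure with loss of methanol. Acid is used because strong base could divert the keto ester into a Dieckmann-type carbocyclisation to a naphthalenediol.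

**Step 3**
Reactants: 4 6,8-dimethoxy-3-pentyl-1H-isochromen-1-one
Product: 5 8-hydroxy-6-methoxy-3-pentyl-1H-isochromen-1-one
Conditions: BCl3 (1.5 equiv), CH2Cl2, −78 → 0 °C; H2O
Reagents that add atoms: none
Why: Chelation-controlled Lewis acid ether cleavage: boron bridges the lactone carbonyl and the peri C8 methoxy oxygen in a six-membered chelate, so chloride removes only that methyl group and the C6 ether is kept.

**Step 4**
Reactants: 6 2,2,6-trimethyl-4H-1,3-dioxin-4-one; 7 acetyl chloride
Product: 8 2,2-dimethyl-6-(2-oxopropyl)-4H-1,3-dioxin-4-one
Conditions: LiN(SiMe3)2, THF, −78 °C; then 7 (0.5 equiv), −78 °C; aq. NH4Cl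
Reagents that add atoms: none
Why: The vinylogous (dienolate) anion of the dioxinone is C-acylated at its γ-carbon, the ring methyl group (vinylogous Claisen acylation); the excess dienolate takes up the more acidic product as its enolate.

**Step 5**
Reactants: 8 2,2-dimethyl-6-(2-oxopropyl)-4H-1,3-dioxin-4-one; 2 hexanoyl chloride
Product: 9 2,2-dimethyl-6-(2,4-dioxononyl)-4H-1,3-dioxin-4-one
Conditions: LiN(i-Pr)2 (2.2 equiv), THF, −78 °C; then 2, −78 °C; aq. NH4Cl
Reagents that add atoms: none
Why: Dianion acylation of the Huckin–Weiler type: the first deprotonation occurs at the doubly activated methylene and the second at the terminal methyl, and the more reactive terminal carbanion is acylated to give the 1,3-diketone.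

**Step 6**
Reactants: 9 2,2-dimethyl-6-(2,4-dioxononyl)-4H-1,3-dioxin-4-one
Product: 10 6-(3-diazo-2,4-dioxononyl)-2,2-dimethyl-4H-1,3-dioxin-4-one
Conditions: 4-acetamidobenzenesulfonyl azide (1.1 equiv), Et3N (1.2 equiv), MeCN, 0 °C, short reaction time
Reagents that add atoms: 4-acetamidobenzenesulfonyl azide, CC(=O)Nc1ccc(cc1)S(=O)(=O)N=[N+]=[N-]
Why: Regitz diazo transfer goes to the methylene between the two ketones, which is clearly more acidic than the methylene between a ketone and the dioxinone ring. Cold, brief exposure to the amine should prevent cyclisation of the diazo group onto that remaining active methylene.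

**Step 7**
Reactants: 5 8-hydroxy-6-methoxy-3-pentyl-1H-isochromen-1-one; 10 6-(3-diazo-2,4-dioxononyl)-2,2-dimethyl-4H-1,3-dioxin-4-one
Product: 11 6-{3-[(6-methoxy-1-oxo-3-pentyl-1H-isochromen-8-yl)oxy]-2,4-dioxononyl}-2,2-dimethyl-4H-1,3-dioxin-4-one (racemic)
Conditions: Rh2(OAc)4 (2 mol %), 5 (2 equiv), 4 Å molecular sieves, CH2Cl2, 40 °C, slow addition of 10
Reagents that add atoms: none
Why: Rhodium carbenoid O–H insertion: loss of dinitrogen gives an electrophilic diacyl carbenoid, the phenol oxygen adds to form an oxonium ylide and a proton shift gives the α-aryloxy 1,3-diketone. Excess phenol and slow addition of 10 should favour this over 1,5 C–H insertion into the pentyl chain; the new stereocentre is racemic and is destroyed in step 9.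

**Step 8**
Reactants: 11 6-{3-[(6-methoxy-1-oxo-3-pentyl-1H-isochromen-8-yl)oxy]-2,4-dioxononyl}-2,2-dimethyl-4H-1,3-dioxin-4-one
Product: 13 prop-2-en-1-yl 6-[(6-methoxy-1-oxo-3-pentyl-1H-isochromen-8-yl)oxy]-3,5,7-trioxododecanoate (racemic), via acylketene 12 (not isolated)
Conditions: prop-2-en-1-ol (20 equiv), toluene, 105 °C; concentrated and used crude
Reagents that add atoms: prop-2-en-1-ol, C=CCO
Why: Thermal retro-hetero-Diels–Alder reaction of the dioxinone releases acetone and acylketene 12, which the primary alcohol captures as the β-keto ester. The large excess of alcohol should outrun internal O-acylation of a diketone enol to a 4-hydroxy-2-pyranone, and the neutral alcohol leaves the ring C lactone closed.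

**Step 9**
Reactants: 13 prop-2-en-1-yl 6-[(6-methoxy-1-oxo-3-pentyl-1H-isochromen-8-yl)oxy]-3,5,7-trioxododecanoate
Product: 15 prop-2-en-1-yl 2,4-dihydroxy-5-[(6-methoxy-1-oxo-3-pentyl-1H-isochromen-8-yl)oxy]-6-pentylbenzoate, via aldol adduct 14 (not isolated)
Conditions: Et3N (3 equiv), CH2Cl2, 0 °C → rt; then AcOH (excess), 40 °C
Reagents that add atoms: none
Why: Triethylamine equilibrates the enolates of 13, and the β-keto ester enolate (chain C2, the future C5') adds to the C7 ketone (the future C6'), the only carbonyl it can reach through a six-membered transition state, to give the cyclohexanedione aldol adduct 14. Ring B closes by a 6-exo-trig aldol, allowed for the enolate in either its enolendo (C2=C3) or enolexo (C2=C1) description. Loss of water by an E1cB path, completed by the acetic acid treatment, and enolisation of the two remaining ring ketones aromatise the ring to 15; the closest known reaction type is the biomimetic aldol aromatisation of 3,5,7-triketo esters derived from diketo-dioxinones to 6-alkyl resorcylates. The stereocentre of 13 and the three of 14 all disappear on aromatisation, so no stereocontrol is needed. The selectivity required is the C2-to-C7 aldol against Claisen closure of C6 onto the ester, aldol of the pentyl α-methylene onto C3, cyclisation through oxygen to pyranones, and retro-Claisen cleavage of the α-aryloxy diketone. The Claisen mode would make C6 quaternary, so its product cannot aromatise and can revert. The pentyl α-methylene is only singly activated and should not be deprotonated by a tertiary amine. Pyranone formation is acid-promoted and acid is added only after the aldol, retro-Claisen cleavage needs a nucleophilic base or solvent that is absent, and the inductive pull of the aryloxy group keeps C7 electrophilic.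

**Step 10**
Reactants: 15 prop-2-en-1-yl 2,4-dihydroxy-5-[(6-methoxy-1-oxo-3-pentyl-1H-isochromen-8-yl)oxy]-6-pentylbenzoate
Product: 17 8-(2,4-dihydroxy-6-pentylphenoxy)-6-methoxy-3-pentyl-1H-isochromen-1-one, via salicylic acid 16 (not isolated)
Conditions: Pd(PPh3)4 (5 mol %), morpholine (3 equiv), THF, rt; then AcOH (excess), toluene, 100 °C
Reagents that add atoms: none
Why: Tsuji–Trost deallylation: zerovalent palladium ionises the allyl ester and morpholine captures the allyl group, so no hydroxide reaches the ring C lactone. The freed acid 16 has hydroxyls ortho and para to the carboxyl and should undergo thermal protodecarboxylation through ipso protonation.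

**Step 11**
Reactants: 17 8-(2,4-dihydroxy-6-pentylphenoxy)-6-methoxy-3-pentyl-1H-isochromen-1-one
Product: 18 8-(2,4-dihydroxy-6-pentylphenoxy)-6-hydroxy-3-pentyl-1H-isochromen-1-one
Conditions: BBr3 (5 equiv), CH2Cl2, −78 °C → rt; H2O
Reagents that add atoms: none
Why: Lewis acid cleavage of the aryl methyl ether: boron binds the ether oxygen and bromide attacks the methyl carbon. The diaryl ether and the enol lactone have no sp3 carbon on oxygen and should survive; the excess reagent allows for the two free phenols.

## Compound list

1 | methyl 2,4-dimethoxy-6-methylbenzoate | COC(=O)c1c(C)cc(OC)cc1OC | starting material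
2 | hexanoyl chloride | CCCCCC(=O)Cl | starting material
3 | methyl 2,4-dimethoxy-6-(2-oxoheptyl)benzoate | CCCCCC(=O)Cc1cc(OC)cc(OC)c1C(=O)OC | intermediate
4 | 6,8-dimethoxy-3-pentyl-1H-isochromen-1-one | CCCCCc1cc2cc(OC)cc(OC)c2c(=O)o1 | intermediate
5 | 8-hydroxy-6-methoxy-3-pentyl-1H-isochromen-1-one | CCCCCc1cc2cc(OC)cc(O)c2c(=O)o1 | intermediate
6 | 2,2,6-trimethyl-4H-1,3-dioxin-4-one | CC1=CC(=O)OC(C)(C)O1 | starting material
7 | acetyl chloride | CC(=O)Cl | starting material
8 | 2,2-dimethyl-6-(2-oxopropyl)-4H-1,3-dioxin-4-one | CC(=O)CC1=CC(=O)OC(C)(C)O1 | intermediate
9 | 2,2-dimethyl-6-(2,4-dioxononyl)-4H-1,3-dioxin-4-one | CCCCCC(=O)CC(=O)CC1=CC(=O)OC(C)(C)O1 | intermediate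
10 | 6-(3-diazo-2,4-dioxononyl)-2,2-dimethyl-4H-1,3-dioxin-4-one | CCCCCC(=O)C(=[N+]=[N-])C(=O)CC1=CC(=O)OC(C)(C)O1 | intermediate
11 | 6-{3-[(6-methoxy-1-oxo-3-pentyl-1H-isochromen-8-yl)oxy]-2,4-dioxononyl}-2,2-dimethyl-4H-1,3-dioxin-4-one (racemic) | CCCCCC(=O)C(Oc1cc(OC)cc2cc(CCCCC)oc(=O)c12)C(=O)CC1=CC(=O)OC(C)(C)O1 | intermediate
12 | 6-[(6-methoxy-1-oxo-3-pentyl-1H-isochromen-8-yl)oxy]dodec-1-ene-1,3,5,7-tetrone (racemic acylketene, not isolated) | CCCCCC(=O)C(Oc1cc(OC)cc2cc(CCCCC)oc(=O)c12)C(=O)CC(=O)C=C=O | intermediate
13 | prop-2-en-1-yl 6-[(6-methoxy-1-oxo-3-pentyl-1H-isochromen-8-yl)oxy]-3,5,7-trioxododecanoate (racemic) | CCCCCC(=O)C(Oc1cc(OC)cc2cc(CCCCC)oc(=O)c12)C(=O)CC(=O)CC(=O)OCC=C | intermediate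
14 | prop-2-en-1-yl 2-hydroxy-3-[(6-methoxy-1-oxo-3-pentyl-1H-isochromen-8-yl)oxy]-4,6-dioxo-2-pentylcyclohexane-1-carboxylate (mixture of stereoisomers and tautomers, not isolated) | CCCCCC1(O)C(Oc2cc(OC)cc3cc(CCCCC)oc(=O)c23)C(=O)CC(=O)C1C(=O)OCC=C | intermediate
15 | prop-2-en-1-yl 2,4-dihydroxy-5-[(6-methoxy-1-oxo-3-pentyl-1H-isochromen-8-yl)oxy]-6-pentylbenzoate | CCCCCc1c(Oc2cc(OC)cc3cc(CCCCC)oc(=O)c23)c(O)cc(O)c1C(=O)OCC=C | intermediate
16 | 2,4-dihydroxy-5-[(6-methoxy-1-oxo-3-pentyl-1H-isochromen-8-yl)oxy]-6-pentylbenzoic acid (not isolated) | CCCCCc1c(Oc2cc(OC)cc3cc(CCCCC)oc(=O)c23)c(O)cc(O)c1C(=O)O | intermediate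
17 | 8-(2,4-dihydroxy-6-pentylphenoxy)-6-methoxy-3-pentyl-1H-isochromen-1-one | CCCCCc1cc2cc(OC)cc(Oc3c(O)cc(O)cc3CCCCC)c2c(=O)o1 | intermediate
18 | 8-(2,4-dihydroxy-6-pentylphenoxy)-6-hydroxy-3-pentyl-1H-isochromen-1-one | CCCCCc1cc2cc(O)cc(Oc3c(O)cc(O)cc3CCCCC)c2c(=O)o1 | target

## Step count and risk

Total step count: 11. Longest linear sequence: 8 steps (steps 1, 2, 3, 7, 8, 9, 10, 11; the branch through steps 4, 5, 6 is equally long).

**Step 9 (key step).** The most acidic proton of 13 is the one on the aryloxy-bearing carbon, so the C7 carbonyl may spend most of its time as part of an enolate, and it is flanked by two substituents. The aldol may then be slow enough for deacylation of the α-aryloxy diketone or closure through oxygen to take over.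
Fallback: it sets out from 5 and returns at 18, bringing ring B in ready-made. Commercial 1,3-dimethoxy-5-pentylbenzene (CCCCCc1cc(OC)cc(OC)c1) would be iodinated with N-iodosuccinimide, para to one methoxy group and ortho to the chain, to give 1-iodo-2,4-dimethoxy-6-pentylbenzene F1. An Ullmann ether synthesis of F1 with 5 (CuI, picolinic acid, K3PO4, DMSO, 90 °C) should give 8-(2,4-dimethoxy-6-pentylphenoxy)-6-methoxy-3-pentyl-1H-isochromen-1-one F2. BBr3 in CH2Cl2 would then remove all three methyl groups to give 18.

**Step 7.** The hydroxyl of 5 is hydrogen-bonded to the lactone carbonyl and is a weak nucleophile. The carbenoid may instead be consumed by 1,5 C–H insertion into its own pentyl chain or by Wolff rearrangement.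
Fallback: it sets out from 9 and returns at 11, replacing carbene chemistry by a substitution. N-Chlorosuccinimide in CH2Cl2 would chlorinate the diketone methylene of 9 to give 6-(3-chloro-2,4-dioxononyl)-2,2-dimethyl-4H-1,3-dioxin-4-one F3. The phenoxide of 5 (K2CO3, acetone, rt) should displace chloride from this doubly activated α-halo ketone to give 11, kept cold and brief so that 11 does not cyclise under the base.

**Step 8.** The acylketene 12 may be captured by an enol oxygen of its own diketone before the alcohol reaches it, giving a pyranone, or the chain may cyclise without control at 105 °C.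
Fallback: it sets out from 11 and returns at 17, generating no ketene. Et3N in CH2Cl2 should induce aldol aromatisation of the dioxinone itself, its C5 adding to the hexanoyl carbonyl, to give 7-hydroxy-6-[(6-methoxy-1-oxo-3-pentyl-1H-isochromen-8-yl)oxy]-2,2-dimethyl-5-pentyl-4H-1,3-benzodioxin-4-one F4. Hot aqueous acid (6 M HCl, 1,4-dioxane, 90 °C) would hydrolyse the acetonide and decarboxylate the resulting acid to give 17.

**Step 5.** O-acylation, double acylation and proton transfer from the product to the dianion may lower the conversion with an acid chloride.
Fallback: it sets out from 6 and returns at 9, using soft enolisation. The lithium dienolate of 6 would be acylated with allyl 3-chloro-3-oxopropanoate (C=CCOC(=O)CC(=O)Cl) to give prop-2-en-1-yl 4-(2,2-dimethyl-4-oxo-4H-1,3-dioxin-6-yl)-3-oxobutanoate F5. C-acylation of F5 with 2 (MgCl2, pyridine, CH2Cl2) should give prop-2-en-1-yl 2-[(2,2-dimethyl-4-oxo-4H-1,3-dioxin-6-yl)acetyl]-3-oxooctanoate F6. Pd(PPh3)4 with morpholine in THF would remove the allyl ester with decarboxylation to give 9.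

## Further compounds

F1 | step 9 | 1-iodo-2,4-dimethoxy-6-pentylbenzene | CCCCCc1cc(OC)cc(OC)c1I
F2 | step 9 | 8-(2,4-dimethoxy-6-pentylphenoxy)-6-methoxy-3-pentyl-1H-isochromen-1-one | CCCCCc1cc2cc(OC)cc(Oc3c(OC)cc(OC)cc3CCCCC)c2c(=O)o1
F3 | step 7 | 6-(3-chloro-2,4-dioxononyl)-2,2-dimethyl-4H-1,3-dioxin-4-one (racemic) | CCCCCC(=O)C(Cl)C(=O)CC1=CC(=O)OC(C)(C)O1
F4 | step 8 | 7-hydroxy-6-[(6-methoxy-1-oxo-3-pentyl-1H-isochromen-8-yl)oxy]-2,2-dimethyl-5-pentyl-4H-1,3-benzodioxin-4-one | CCCCCc1c(Oc2cc(OC)cc3cc(CCCCC)oc(=O)c23)c(O)cc2OC(C)(C)OC(=O)c12
F5 | step 5 | prop-2-en-1-yl 4-(2,2-dimethyl-4-oxo-4H-1,3-dioxin-6-yl)-3-oxobutanoate | C=CCOC(=O)CC(=O)CC1=CC(=O)OC(C)(C)O1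
F6 | step 5 | prop-2-en-1-yl 2-[(2,2-dimethyl-4-oxo-4H-1,3-dioxin-6-yl)acetyl]-3-oxooctanoate (racemic) | CCCCCC(=O)C(C(=O)OCC=C)C(=O)CC1=CC(=O)OC(C)(C)O1
A1 | alternative 1 | 3-hydroxy-5-pentylphenyl 2-(hept-1-yn-1-yl)-6-hydroxy-4-methoxybenzoate | CCCCCC#Cc1cc(OC)cc(O)c1C(=O)Oc1cc(O)cc(CCCCC)c1
A2 | alternative 1 | 1-(hept-1-yn-1-yl)-8-hydroxy-3-methoxy-6-pentyl-11H-dibenzo[b,e][1,4]dioxepin-11-one | CCCCCC#Cc1cc(OC)cc2Oc3c(CCCCC)cc(O)cc3OC(=O)c12
A3 | alternative 2 | 3-(2,4-dimethoxy-6-pentylphenoxy)-5-methoxy-2-(trimethylsilyl)phenyl trifluoromethanesulfonate | CCCCCc1cc(OC)cc(OC)c1Oc1cc(OC)cc(OS(=O)(=O)C(F)(F)F)c1[Si](C)(C)C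
A4 | alternative 2 | dimethyl malonate | COC(=O)CC(=O)OC
A5 | alternative 2 | methyl 2-(2,4-dimethoxy-6-pentylphenoxy)-4-methoxy-6-(2-methoxy-2-oxoethyl)benzoate | COC(=O)Cc1cc(OC)cc(Oc2c(OC)cc(OC)cc2CCCCC)c1C(=O)OC
A6 | alternative 3 | 5-(2,4-dimethoxy-6-pentylphenoxy)-3-methoxybicyclo[4.2.0]octa-1,3,5-trien-7-one | O=C1Cc2cc(OC)cc(Oc3c(OC)cc(OC)cc3CCCCC)c21
A7 | alternative 3 | hexanal | CCCCCC=O
A8 | alternative 3 | 8-(2,4-dimethoxy-6-pentylphenoxy)-6-methoxy-3-pentyl-3,4-dihydro-1H-isochromen-1-one (racemic) | CCCCCC1Cc2cc(OC)cc(Oc3c(OC)cc(OC)cc3CCCCC)c2C(=O)O1
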